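**Remark (one line):** the decalin is numbered as in labdanes (ring A = C1–C5, C10; ring B = C5–C10; C11–C16 side chain; methyls C17 on C8, C18/C19 on C4, C20 on C10), α is the face opposite to the C10 methyl; 1 and 13 are taken as commercially available.

## Retrosynthetic overview

1. Target = 2α,7α-diacetoxy-6β-(3-methylbutanoyloxy)labda-8,13E-dien-15-ol. The esters come last from a 7α-hydroxy-Δ8-6-ketone: 7α-O by oxygenation of the C6 dienolate, 6β-OH by hydride from the open α face.
2. C9–C11 and the C8=C9 alkene come from a B-alkyl Suzuki–Miyaura coupling of a C9 enol triflate, made from a trans-fused decalin-6,9-dione.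
3. Ring A is closed last, at C4–C5: a hydrogen-atom-transfer radical cyclization of a C10-tethered isopropenyl group onto C5 of a 4-methoxy-2,4-dienone ring B, then hydrolysis and equilibration to the trans dione.
4. Enabling feature: the C6 oxygen sits next to C5, and C9 (where the side chain goes) is para to C6 in ring B. Written with O at C6 and C9 (p-quinone pattern: C9=O, C8=C7, C6(OMe)=C5), ring B becomes a dienone whose δ-carbon is C5; afterwards C6 returns as a ketone that lets C5 equilibrate to trans.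
5. Ring order: ring B (from phenol 1) → ring A (key step). C10 is set by Pd catalysis, C2 by a chiral allylborane; C5, C7 and C6 are relayed by the substrate.

Key step: step 7

## Route

**Step 1**
Reactants: 1 4-methoxy-2,6-dimethylphenol
Product: 2 4,4-dimethoxy-2,6-dimethylcyclohexa-2,5-dien-1-one
Conditions: PhI(OAc)2, MeOH, 0 °C
Reagents that add atoms: methanol, CO
Why: Oxidative dearomatization of a para-methoxyphenol in methanol should trap the phenoxenium ion at the methoxy-bearing carbon and give the p-quinone monoketal (no stereocenter).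

**Step 2**
Reactants: 2 4,4-dimethoxy-2,6-dimethylcyclohexa-2,5-dien-1-one
Product: 3 triethyl[(4,4-dimethoxy-2,6-dimethylcyclohexa-1,5-dien-1-yl)oxy]silane
Conditions: Et3SiH, RhCl(PPh3)3 (cat.), THF, 50 °C; filtration through basic alumina
Reagents that add atoms: triethylsilane, CC[SiH](CC)CC
Why: Rhodium-catalysed 1,4-hydrosilylation of one of the two equivalent enone arms should give the regiodefined silyl dienol ether, which is no longer an enone, so the second arm is spared.

**Step 3**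
Reactants: 3 triethyl[(4,4-dimethoxy-2,6-dimethylcyclohexa-1,5-dien-1-yl)oxy]silane
Product: 4 (S)-6-allyl-4,4-dimethoxy-2,6-dimethylcyclohex-2-en-1-one
Conditions: diallyl carbonate, Pd2(dba)3 (cat.), (R)-t-BuPHOX (cat.), Bu4N[Ph3SiF2] (cat.), THF, 25 °C
Reagents that add atoms: diallyl carbonate, C=CCOC(=O)OCC=C
Why: Enantioselective Tsuji–Trost allylation of the fluoride-released tetrasubstituted enolate should build the quaternary C10, the PHOX ligand choosing the enolate face (the (R)-ligand is proposed by analogy with 2-methylcyclohexanone-derived enolates; the enantiomeric ligand would be used if the sense were opposite).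

**Step 4**
Reactants: 4 (S)-6-allyl-4,4-dimethoxy-2,6-dimethylcyclohex-2-en-1-one
Product: 5 2-[(1S)-5,5-dimethoxy-1,3-dimethyl-2-oxocyclohex-3-en-1-yl]acetaldehyde
Conditions: OsO4 (cat.), NaIO4, 2,6-lutidine, dioxane/H2O, 25 °C
Reagents that add atoms: sodium periodate, [Na+].[O-]I(=O)(=O)=O
Why: Lemieux–Johnson cleavage should take the terminal monosubstituted alkene in preference to the electron-poor trisubstituted enone alkene.

**Step 5**
Reactants: 5 2-[(1S)-5,5-dimethoxy-1,3-dimethyl-2-oxocyclohex-3-en-1-yl]acetaldehyde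
Product: 6 (6S)-6-[(2S)-2-hydroxy-4-methylpent-4-en-1-yl]-4,4-dimethoxy-2,6-dimethylcyclohex-2-en-1-one
Conditions: (−)-B-(2-methylallyl)diisopinocampheylborane (from (+)-α-pinene), Et2O, −78 °C; then HOCH2CH2NH2, 25 °C
Reagents that add atoms: (−)-B-(2-methylallyl)diisopinocampheylborane, CC(=C)CB([C@@H]1C[C@@H]2C[C@H]([C@H]1C)C2(C)C)[C@@H]1C[C@@H]2C[C@H]([C@H]1C)C2(C)C
Why: Asymmetric allylboration through a closed six-membered chair transition state should set C2 (S) under reagent control, the aldehyde reacting far faster than the hindered conjugated ketone.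

**Step 6**
Reactants: 6 (6S)-6-[(2S)-2-hydroxy-4-methylpent-4-en-1-yl]-4,4-dimethoxy-2,6-dimethylcyclohex-2-en-1-one
Product: 7 (6S)-6-[(2S)-2-(tert-butyldimethylsilyloxy)-4-methylpent-4-en-1-yl]-4-methoxy-2,6-dimethylcyclohexa-2,4-dien-1-one
Conditions: TBSOTf, i-Pr2NEt, CH2Cl2, −78 °C; then TMSOTf, −20 to 20 °C; Et3N-deactivated silica
Reagents that add atoms: tert-butyldimethylsilyl triflate, CC(C)(C)[Si](C)(C)OS(=O)(=O)C(F)(F)F
Why: O-silylation followed by silyl triflate/amine elimination of methanol from the allylic dimethyl ketal should give the methyl dienol ether, which can only form toward C5 because C5 carries the only hydrogens next to the ketal carbon.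

**Step 7**
Reactants: 7 (6S)-6-[(2S)-2-(tert-butyldimethylsilyloxy)-4-methylpent-4-en-1-yl]-4-methoxy-2,6-dimethylcyclohexa-2,4-dien-1-one
Product: 10 trans-fused (5α-H) 2α-(tert-butyldimethylsilyloxy)-4,4,8α,10β-tetramethyldecalin-6,9-dione, via cis-fused methyl enol ether 8 (not isolated), via cis-fused 6,9-dione 9 (not isolated)
Conditions: Fe(acac)3, PhSiH3, EtOH, 0.01 M, 25 °C; then oxalic acid (aq), THF, 25 °C; then NaOH (aq), 40 °C, N2
Reagents that add atoms: water, O
Why: Proposed new method: an iron hydride formed from Fe(acac)3 and PhSiH3 should transfer a hydrogen atom to the terminal CH2 of the 1,1-disubstituted alkene, and the tertiary C4 radical should add 6-exo-trig to C5, the δ-terminus of the 4-methoxy-2,4-dienone (the donor sits on the γ-carbon C6, where the LUMO has little weight, so C5 stays a good acceptor); the closest known reaction type is the iron-mediated hydrogen-atom-transfer olefin–enone reductive coupling (intramolecular Giese cyclization), extended here from 1,4- to 1,6-addition. The captodative dienoxyl radical should be reduced by divalent iron to the dienolate and protonated at C8, so ring A closes in one 6-exo event, creating the quaternary C4 with its second methyl and leaving C6 as methyl enol ether and C9 as ketone. The tether can reach only the face of the flat dienone on which it is attached, so 8 is cis-fused; aqueous acid then unmasks the C6 ketone and base equilibrates C5 (next to C6=O) and C8 (next to C9=O). The trans fusion should be favoured for the 4,4,10-trimethyl pattern and the C8 methyl should go equatorial, away from the axial C10 methyl, so the cis adduct and both C8 epimers funnel into one dione while C2 and C10 stay untouched. The step needs chemoselective hydrogen-atom transfer to the isopropenyl group (the C5=C6 enol ether is trisubstituted and flanked by quaternary C10) and attack at C5 only (C7 would need an eight-membered transition state); 25 °C and high dilution should suppress [4+2] reactions of the 2,4-dienone.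

**Step 8**
Reactants: 10 trans-fused (5α-H) 2α-(tert-butyldimethylsilyloxy)-4,4,8α,10β-tetramethyldecalin-6,9-dione
Product: 12 2α-(tert-butyldimethylsilyloxy)-6-(triethylsilyloxy)-4,4,8,10β-tetramethyl-5α-decala-6,8-dien-9-yl triflate, via triethylsilyl enol ether ketone 11 (not isolated)
Conditions: KN(SiMe3)2 (1.05 equiv), THF, −78 °C; Et3SiCl; then KN(SiMe3)2 (1.3 equiv); N-(5-chloropyridin-2-yl)triflimide, −78 to 0 °C
Reagents that add atoms: chlorotriethylsilane, CC[Si](Cl)(CC)CC; N-(5-chloropyridin-2-yl)bis(trifluoromethanesulfonyl)imide, FC(F)(F)S(=O)(=O)N(c1ccc(Cl)cn1)S(=O)(=O)C(F)(F)F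
Why: Kinetic deprotonation should take the C7 methylene rather than the C8 methine or the buried C5–H, so C6 is masked as its silyl enol ether; the remaining ketone can enolize only toward C8 (C10 is quaternary) and its enolate is O-triflated.

**Step 9**
Reactants: 13 (E)-3-methylpent-2-en-4-yn-1-ol
Product: 14 (E)-tert-butyl[(3-methylpent-2-en-4-yn-1-yl)oxy]diphenylsilane
Conditions: TBDPSCl, imidazole, DMF, 25 °C
Reagents that add atoms: tert-butyl(chloro)diphenylsilane, CC(C)(C)[Si](Cl)(c1ccccc1)c1ccccc1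
Why: Standard silylation of a primary allylic alcohol; the E alkene is not touched.

**Step 10**
Reactants: 14 (E)-tert-butyl[(3-methylpent-2-en-4-yn-1-yl)oxy]diphenylsilane
Product: 15 (E)-tert-butyl[(3-methylpenta-2,4-dien-1-yl)oxy]diphenylsilane
Conditions: H2 (1 atm), Pd/CaCO3 poisoned with Pb(OAc)2, quinoline, hexane, 25 °C
Reagents that add atoms: none
Why: Semihydrogenation of the terminal alkyne should stop at the vinyl group and leave the trisubstituted E alkene unchanged.

**Step 11**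
Reactants: 12 2α-(tert-butyldimethylsilyloxy)-6-(triethylsilyloxy)-4,4,8,10β-tetramethyl-5α-decala-6,8-dien-9-yl triflate; 15 (E)-tert-butyl[(3-methylpenta-2,4-dien-1-yl)oxy]diphenylsilane
Product: 17 2α-(tert-butyldimethylsilyloxy)-15-(tert-butyldiphenylsilyloxy)-6-(triethylsilyloxy)labda-6,8,13E-triene, via B-alkyl-9-BBN 16 (not isolated)
Conditions: 15, 9-BBN, THF, 0 to 25 °C; then 12, Pd(dppf)Cl2 (cat.), AsPh3, Cs2CO3, DMF/H2O, 25 °C
Reagents that add atoms: none
Why: 9-BBN should add to the unsubstituted terminus of the vinyl group only, and B-alkyl Suzuki–Miyaura coupling with the hindered enol triflate should form C9–C11 and fix the tetrasubstituted C8=C9 alkene.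

**Step 12**
Reactants: 17 2α-(tert-butyldimethylsilyloxy)-15-(tert-butyldiphenylsilyloxy)-6-(triethylsilyloxy)labda-6,8,13E-triene
Product: 19 2α-(tert-butyldimethylsilyloxy)-15-(tert-butyldiphenylsilyloxy)-7α-hydroxylabda-8,13E-dien-6-one, via lithium dienolate 18 (not isolated)
Conditions: MeLi, THF, 0 °C; then 2-(phenylsulfonyl)-3-phenyloxaziridine, −78 °C; NH4Cl (aq)
Reagents that add atoms: 2-(phenylsulfonyl)-3-phenyloxaziridine, O=S(=O)(c1ccccc1)N1OC1c1ccccc1
Why: MeLi should cleave only the enol O–Si bond, and electrophilic hydroxylation of the dienolate should occur at the α-carbon C7 from the α face, the β face being shielded by the axial C4 and C10 methyls.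

**Step 13**
Reactants: 19 2α-(tert-butyldimethylsilyloxy)-15-(tert-butyldiphenylsilyloxy)-7α-hydroxylabda-8,13E-dien-6-one
Product: 20 15-(tert-butyldiphenylsilyloxy)-2α,7α-dihydroxylabda-8,13E-dien-6-one
Conditions: HF·pyridine, pyridine, THF, 0 to 25 °C
Reagents that add atoms: none
Why: Buffered HF should cleave the secondary TBS ether well before the primary TBDPS ether, without base that could isomerize the α-ketol.

**Step 14**
Reactants: 20 15-(tert-butyldiphenylsilyloxy)-2α,7α-dihydroxylabda-8,13E-dien-6-one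
Product: 21 2α,7α-diacetoxy-15-(tert-butyldiphenylsilyloxy)labda-8,13E-dien-6-one
Conditions: Ac2O, DMAP, pyridine, CH2Cl2, 0 °C
Reagents that add atoms: acetic anhydride, CC(=O)OC(C)=O
Why: Both remaining hydroxyls are secondary and accessible, so one acetylation should install both acetates of the target.

**Step 15**
Reactants: 21 2α,7α-diacetoxy-15-(tert-butyldiphenylsilyloxy)labda-8,13E-dien-6-one
Product: 22 2α,7α-diacetoxy-15-(tert-butyldiphenylsilyloxy)labda-8,13E-dien-6β-ol
Conditions: NaBH4, CeCl3·7H2O, MeOH/THF, −40 °C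
Reagents that add atoms: none
Why: In this Luche reduction hydride should approach C6 from the α face, because the β face is blocked by the syn-axial C4 and C10 methyls, giving the axial 6β-alcohol; the esters survive and the trans-diaxial arrangement prevents acetyl migration.

**Step 16**
Reactants: 22 2α,7α-diacetoxy-15-(tert-butyldiphenylsilyloxy)labda-8,13E-dien-6β-ol
Product: 23 2α,7α-diacetoxy-15-(tert-butyldiphenylsilyloxy)labda-8,13E-dien-6β-yl 3-methylbutanoate
Conditions: 3-methylbutanoyl chloride, DMAP, pyridine, CH2Cl2, 40 °C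
Reagents that add atoms: 3-methylbutanoyl chloride, CC(C)CC(=O)Cl
Why: DMAP-catalysed acylation with the acid chloride should overcome the hindrance of the axial 6β-hydroxyl, the only free hydroxyl left.

**Step 17**
Reactants: 23 2α,7α-diacetoxy-15-(tert-butyldiphenylsilyloxy)labda-8,13E-dien-6β-yl 3-methylbutanoate
Product: 24 2α,7α-diacetoxy-15-hydroxylabda-8,13E-dien-6β-yl 3-methylbutanoate (CNP0257091.1)
Conditions: HF·pyridine, THF, 25 °C
Reagents that add atoms: none
Why: Acidic fluoride should remove the primary TBDPS ether while the three esters and both alkenes stay intact.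

## Compound list

1 | 4-methoxy-2,6-dimethylphenol | COc1cc(C)c(O)c(C)c1 | starting material
2 | 4,4-dimethoxy-2,6-dimethylcyclohexa-2,5-dien-1-one | COC1(OC)C=C(C)C(=O)C(C)=C1 | intermediate
3 | triethyl[(4,4-dimethoxy-2,6-dimethylcyclohexa-1,5-dien-1-yl)oxy]silane | CC[Si](CC)(CC)OC1=C(C)CC(OC)(OC)C=C1C | intermediate
4 | (S)-6-allyl-4,4-dimethoxy-2,6-dimethylcyclohex-2-en-1-one | C=CC[C@@]1(C)CC(OC)(OC)C=C(C)C1=O | intermediate
5 | 2-[(1S)-5,5-dimethoxy-1,3-dimethyl-2-oxocyclohex-3-en-1-yl]acetaldehyde | O=CC[C@@]1(C)CC(OC)(OC)C=C(C)C1=O | intermediate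
6 | (6S)-6-[(2S)-2-hydroxy-4-methylpent-4-en-1-yl]-4,4-dimethoxy-2,6-dimethylcyclohex-2-en-1-one | CC(=C)C[C@H](O)C[C@@]1(C)CC(OC)(OC)C=C(C)C1=O | intermediate
7 | (6S)-6-[(2S)-2-(tert-butyldimethylsilyloxy)-4-methylpent-4-en-1-yl]-4-methoxy-2,6-dimethylcyclohexa-2,4-dien-1-one | CC(=C)C[C@H](O[Si](C)(C)C(C)(C)C)C[C@@]1(C)C=C(OC)C=C(C)C1=O | intermediate
8 | cis-fused (5β-H) 2α-(tert-butyldimethylsilyloxy)-6-methoxy-4,4,8,10β-tetramethyldecal-6-en-9-one (C8 epimers) | CC(C)(C)[Si](C)(C)O[C@H]1CC(C)(C)[C@H]2C(OC)=CC(C)C(=O)[C@@]2(C)C1 | intermediate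
9 | cis-fused (5β-H) 2α-(tert-butyldimethylsilyloxy)-4,4,8,10β-tetramethyldecalin-6,9-dione (C8 epimers) | CC(C)(C)[Si](C)(C)O[C@H]1CC(C)(C)[C@H]2C(=O)CC(C)C(=O)[C@@]2(C)C1 | intermediate
10 | trans-fused (5α-H) 2α-(tert-butyldimethylsilyloxy)-4,4,8α,10β-tetramethyldecalin-6,9-dione | CC(C)(C)[Si](C)(C)O[C@H]1CC(C)(C)[C@@H]2C(=O)C[C@@H](C)C(=O)[C@@]2(C)C1 | intermediate
11 | trans-fused 2α-(tert-butyldimethylsilyloxy)-6-(triethylsilyloxy)-4,4,8α,10β-tetramethyldecal-6-en-9-one | CC(C)(C)[Si](C)(C)O[C@H]1CC(C)(C)[C@@H]2C(O[Si](CC)(CC)CC)=C[C@@H](C)C(=O)[C@@]2(C)C1 | intermediate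
12 | 2α-(tert-butyldimethylsilyloxy)-6-(triethylsilyloxy)-4,4,8,10β-tetramethyl-5α-decala-6,8-dien-9-yl triflate | CC(C)(C)[Si](C)(C)O[C@H]1CC(C)(C)[C@@H]2C(O[Si](CC)(CC)CC)=CC(C)=C(OS(=O)(=O)C(F)(F)F)[C@@]2(C)C1 | intermediate
13 | (E)-3-methylpent-2-en-4-yn-1-ol | C#C/C(C)=C/CO | starting material
14 | (E)-tert-butyl[(3-methylpent-2-en-4-yn-1-yl)oxy]diphenylsilane | C#C/C(C)=C/CO[Si](c1ccccc1)(c1ccccc1)C(C)(C)C | intermediate
15 | (E)-tert-butyl[(3-methylpenta-2,4-dien-1-yl)oxy]diphenylsilane | C=C/C(C)=C/CO[Si](c1ccccc1)(c1ccccc1)C(C)(C)C | intermediate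
16 | 9-[(E)-5-(tert-butyldiphenylsilyloxy)-3-methylpent-3-en-1-yl]-9-borabicyclo[3.3.1]nonane | B1(CC/C(C)=C/CO[Si](c2ccccc2)(c2ccccc2)C(C)(C)C)C2CCCC1CCC2 | intermediate
17 | 2α-(tert-butyldimethylsilyloxy)-15-(tert-butyldiphenylsilyloxy)-6-(triethylsilyloxy)labda-6,8,13E-triene | CC(C)(C)[Si](C)(C)O[C@H]1CC(C)(C)[C@@H]2C(O[Si](CC)(CC)CC)=CC(C)=C(CC/C(C)=C/CO[Si](c3ccccc3)(c3ccccc3)C(C)(C)C)[C@@]2(C)C1 | intermediate
18 | lithium dienolate of 2α-(tert-butyldimethylsilyloxy)-15-(tert-butyldiphenylsilyloxy)labda-8,13E-dien-6-one | [Li+].CC(C)(C)[Si](C)(C)O[C@H]1CC(C)(C)[C@@H]2C([O-])=CC(C)=C(CC/C(C)=C/CO[Si](c3ccccc3)(c3ccccc3)C(C)(C)C)[C@@]2(C)C1 | intermediate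
19 | 2α-(tert-butyldimethylsilyloxy)-15-(tert-butyldiphenylsilyloxy)-7α-hydroxylabda-8,13E-dien-6-one | CC(C)(C)[Si](C)(C)O[C@H]1CC(C)(C)[C@@H]2C(=O)[C@@H](O)C(C)=C(CC/C(C)=C/CO[Si](c3ccccc3)(c3ccccc3)C(C)(C)C)[C@@]2(C)C1 | intermediate
20 | 15-(tert-butyldiphenylsilyloxy)-2α,7α-dihydroxylabda-8,13E-dien-6-one | O[C@H]1CC(C)(C)[C@@H]2C(=O)[C@@H](O)C(C)=C(CC/C(C)=C/CO[Si](c3ccccc3)(c3ccccc3)C(C)(C)C)[C@@]2(C)C1 | intermediate
21 | 2α,7α-diacetoxy-15-(tert-butyldiphenylsilyloxy)labda-8,13E-dien-6-one | CC(=O)O[C@H]1CC(C)(C)[C@@H]2C(=O)[C@@H](OC(C)=O)C(C)=C(CC/C(C)=C/CO[Si](c3ccccc3)(c3ccccc3)C(C)(C)C)[C@@]2(C)C1 | intermediate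
22 | 2α,7α-diacetoxy-15-(tert-butyldiphenylsilyloxy)labda-8,13E-dien-6β-ol | CC(=O)O[C@H]1CC(C)(C)[C@@H]2[C@H](O)[C@@H](OC(C)=O)C(C)=C(CC/C(C)=C/CO[Si](c3ccccc3)(c3ccccc3)C(C)(C)C)[C@@]2(C)C1 | intermediate
23 | 2α,7α-diacetoxy-15-(tert-butyldiphenylsilyloxy)labda-8,13E-dien-6β-yl 3-methylbutanoate | CC(=O)O[C@H]1CC(C)(C)[C@@H]2[C@H](OC(=O)CC(C)C)[C@@H](OC(C)=O)C(C)=C(CC/C(C)=C/CO[Si](c3ccccc3)(c3ccccc3)C(C)(C)C)[C@@]2(C)C1 | intermediate
24 | 2α,7α-diacetoxy-15-hydroxylabda-8,13E-dien-6β-yl 3-methylbutanoate (2S,5S,6S,7S,10S) | CC(=O)O[C@H]1CC(C)(C)[C@@H]2[C@H](OC(=O)CC(C)C)[C@@H](OC(C)=O)C(C)=C(CC/C(C)=C/CO)[C@@]2(C)C1 | target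

## Step count and risks

Total step count: 17. Longest linear sequence: 15 steps (steps 1–8 and 11–17, from 1 to 24).

**Step 7 (Proposed new method).** What may go wrong: the tertiary radical is reduced by a second hydrogen-atom transfer, or hydrogen-atom transfer goes to the enol ether, before the congested closure at C5. The fallback makes the same bond by polar chemistry; it sets out from 6 and comes back at 10. The ketal of 6 is hydrolysed (aqueous AcOH) and anhydrous HCl is added across the isopropenyl group (CH2Cl2, −30 °C) to give the tertiary chloride, (6S)-6-[(2R)-4-chloro-2-hydroxy-4-methylpentyl]-2,6-dimethylcyclohex-2-ene-1,4-dione F1. TBSOTf/Et3N silylates the alcohol and enolizes the C6 ketone toward C5, its only enolizable position, giving the bis-silyl dienol ether F2. TiCl4 (CH2Cl2, −78 °C) ionizes the chloride and the silyl enol ether attacks through C5 (Lewis acid-mediated α-tert-alkylation of a silyl enol ether); DBU then equilibrates C5 to the trans-fused ene-dione F3. Hydrogenation of the C7=C8 bond (H2, Pd/C) and brief base equilibration at C8 give 10.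

**Step 8.** What may go wrong: the first deprotonation is not selective for the C7 methylene, so the wrong carbonyl is carried on as the triflate. The fallback masks C6 by acid chemistry instead of kinetic enolization; it sets out from 10 and comes back at 19. HC(OMe)3/MeOH with camphorsulfonic acid converts the more accessible C6 carbonyl into the trans-fused methyl enol ether F4 (the C5 epimer of 8). KN(SiMe3)2 and the pyridyl triflimide give the enol triflate F5 (only C8 can be deprotonated), and B-alkyl Suzuki–Miyaura coupling with 16 gives the methyl dienol ether F6. Aqueous oxalic acid hydrolyses F6 by kinetic protonation at C7 to the β,γ-unsaturated ketone F7. KN(SiMe3)2 at −78 °C followed by the oxaziridine gives 19.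

**Step 12.** What may go wrong: the oxidant attacks the γ-carbon C9, or the free α-ketol isomerizes to the conjugated 6-hydroxy-7-ketone under the basic conditions. The fallback delivers the oxygen as acetate to the neutral silyl dienol ether; it sets out from 17 and comes back at 21. Pb(OAc)4 (CH2Cl2, −40 °C; α-acetoxylation of a silyl enol ether from the α face) gives the 7α-acetoxy ketone F8. HF·pyridine removes the C2 silyl ether to give the 2α-hydroxy 7α-acetate F9, and Ac2O/DMAP acetylates C2 to give 21.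

## Further compounds

F1 | step 7 | (6S)-6-[(2R)-4-chloro-2-hydroxy-4-methylpentyl]-2,6-dimethylcyclohex-2-ene-1,4-dione | CC(C)(Cl)C[C@H](O)C[C@@]1(C)CC(=O)C=C(C)C1=O
F2 | step 7 | (6S)-4-(tert-butyldimethylsilyloxy)-6-[(2R)-2-(tert-butyldimethylsilyloxy)-4-chloro-4-methylpentyl]-2,6-dimethylcyclohexa-2,4-dien-1-one | CC(C)(Cl)C[C@H](O[Si](C)(C)C(C)(C)C)C[C@@]1(C)C=C(O[Si](C)(C)C(C)(C)C)C=C(C)C1=O
F3 | step 7 | trans-fused (5α-H) 2α-(tert-butyldimethylsilyloxy)-4,4,8,10β-tetramethyldecal-7-ene-6,9-dione | CC(C)(C)[Si](C)(C)O[C@H]1CC(C)(C)[C@@H]2C(=O)C=C(C)C(=O)[C@@]2(C)C1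
F4 | step 8 | trans-fused (5α-H) 2α-(tert-butyldimethylsilyloxy)-6-methoxy-4,4,8α,10β-tetramethyldecal-6-en-9-one | CC(C)(C)[Si](C)(C)O[C@H]1CC(C)(C)[C@@H]2C(OC)=C[C@@H](C)C(=O)[C@@]2(C)C1
F5 | step 8 | 2α-(tert-butyldimethylsilyloxy)-6-methoxy-4,4,8,10β-tetramethyl-5α-decala-6,8-dien-9-yl triflate | CC(C)(C)[Si](C)(C)O[C@H]1CC(C)(C)[C@@H]2C(OC)=CC(C)=C(OS(=O)(=O)C(F)(F)F)[C@@]2(C)C1
F6 | step 8 | 2α-(tert-butyldimethylsilyloxy)-15-(tert-butyldiphenylsilyloxy)-6-methoxylabda-6,8,13E-triene | CC(C)(C)[Si](C)(C)O[C@H]1CC(C)(C)[C@@H]2C(OC)=CC(C)=C(CC/C(C)=C/CO[Si](c3ccccc3)(c3ccccc3)C(C)(C)C)[C@@]2(C)C1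
F7 | step 8 | 2α-(tert-butyldimethylsilyloxy)-15-(tert-butyldiphenylsilyloxy)labda-8,13E-dien-6-one | CC(C)(C)[Si](C)(C)O[C@H]1CC(C)(C)[C@@H]2C(=O)CC(C)=C(CC/C(C)=C/CO[Si](c3ccccc3)(c3ccccc3)C(C)(C)C)[C@@]2(C)C1
F8 | step 12 | 7α-acetoxy-2α-(tert-butyldimethylsilyloxy)-15-(tert-butyldiphenylsilyloxy)labda-8,13E-dien-6-one | CC(C)(C)[Si](C)(C)O[C@H]1CC(C)(C)[C@@H]2C(=O)[C@@H](OC(C)=O)C(C)=C(CC/C(C)=C/CO[Si](c3ccccc3)(c3ccccc3)C(C)(C)C)[C@@]2(C)C1
F9 | step 12 | 7α-acetoxy-15-(tert-butyldiphenylsilyloxy)-2α-hydroxylabda-8,13E-dien-6-one | O[C@H]1CC(C)(C)[C@@H]2C(=O)[C@@H](OC(C)=O)C(C)=C(CC/C(C)=C/CO[Si](c3ccccc3)(c3ccccc3)C(C)(C)C)[C@@]2(C)C1
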